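Diffractaic acid has no stereogenic element, so the route needs no asymmetric step. Everything rests on cutting ring A, the pentasubstituted 2,4-dioxygenated 3,6-dimethylbenzoyl ring (C5 carries H), at C1–C2 and C5–C6. C1, C6 and the 6-methyl come from a but-2-ynoate already esterified to O4 of ring B. C2–C5, with both oxygens and the 3-methyl, come from a 1,1,3-trioxygenated silyl ketene acetal diene. One Diels–Alder/aromatization thus builds the crowded ring A around the depside carbonyl instead of acylating with a di-ortho-substituted acid. The precursor is the 4-O-but-2-ynoate of benzyl 2-benzyloxy-4-hydroxy-3,6-dimethylbenzoate.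

Key step: step 8

Assumption: the target is achiral (no stereocentre, no stereogenic axis), so the request for a single enantiomer is met by the constitution alone; methyl 2-methylacetoacetate is used as the racemate and its stereocentre disappears in step 6.

Step 1
Reactants: 1 methyl 2,4-dihydroxy-3,6-dimethylbenzoate
Product: 2 methyl 4-(allyloxy)-2-hydroxy-3,6-dimethylbenzoate
Conditions: allyl bromide (1.1 equiv), K2CO3, acetone, reflux
Reagents that add atoms: allyl bromide, C=CCBr
Why: Williamson etherification; the 4-OH is the more acidic, unchelated phenol, whereas the 2-OH is hydrogen-bonded to the ester carbonyl and flanked by the 3-methyl, so one equivalent of allyl bromide with a weak base should alkylate O4 only.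

Step 2
Reactants: 2 methyl 4-(allyloxy)-2-hydroxy-3,6-dimethylbenzoate
Product: 3 4-(allyloxy)-2-hydroxy-3,6-dimethylbenzoic acid
Conditions: KOH, aq. DMSO, 80–90 °C; then cold 1 M HCl to pH 2 at 0 °C
Reagents that add atoms: potassium hydroxide, [K+].[OH-]
Why: Saponification (BAc2) of a hindered, phenoxide-deactivated salicylate, for which hydroxide in aqueous DMSO is the usual remedy; the allyl ether is base-stable and cold acidification should keep the electron-rich salicylic acid from decarboxylating.

Step 3
Reactants: 3 4-(allyloxy)-2-hydroxy-3,6-dimethylbenzoic acid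
Product: 4 benzyl 4-(allyloxy)-2-(benzyloxy)-3,6-dimethylbenzoate
Conditions: BnBr (2.5 equiv), K2CO3, DMF, 60 °C
Reagents that add atoms: benzyl bromide, BrCc1ccccc1
Why: Double SN2 O-alkylation (carboxylate esterification plus Williamson etherification) in one flask; in DMF the carboxylate reacts first and the chelated 2-phenoxide follows on warming with excess benzyl bromide.

Step 4
Reactants: 4 benzyl 4-(allyloxy)-2-(benzyloxy)-3,6-dimethylbenzoate
Product: 5 benzyl 2-(benzyloxy)-4-hydroxy-3,6-dimethylbenzoate
Conditions: Pd(PPh3)4 (cat.), morpholine, THF, rt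
Reagents that add atoms: none
Why: Pd(0)-catalysed deallylation (Tsuji–Trost allyl transfer to an amine); only the allyl aryl ether ionises under these conditions, so the benzyl ether and benzyl ester should remain and the 4-OH is released alone.

Step 5
Reactants: 5 benzyl 2-(benzyloxy)-4-hydroxy-3,6-dimethylbenzoate; 6 but-2-ynoic acid
Product: 7 benzyl 2-(benzyloxy)-4-(but-2-ynoyloxy)-3,6-dimethylbenzoate
Conditions: DCC, DMAP (cat.), CH2Cl2, 0 °C to rt
Reagents that add atoms: none
Why: Steglich esterification; 5 has a single free hydroxyl, and carbodiimide activation at low temperature with only catalytic DMAP should acylate it before the base can isomerise or add to the ynoate.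

Step 6
Reactants: 8 methyl 2-methyl-3-oxobutanoate (methyl 2-methylacetoacetate, racemic)
Product: 10 methyl (E)-3-methoxy-2-methylbut-2-enoate, via dimethyl ketal 9 (not isolated)
Conditions: HC(OMe)3, H2SO4 (cat.), rt; then distillation
Reagents that add atoms: trimethyl orthoformate, COC(OC)OC
Why: Acid-catalysed ketalisation with an orthoester followed by elimination of methanol to the conjugated β-methoxy enoate (O-methylation of a β-keto ester that avoids C-alkylation); the stereocentre of 8 is erased, and any Z isomer would converge with the E isomer in step 7.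

Step 7
Reactants: 10 methyl (E)-3-methoxy-2-methylbut-2-enoate
Product: 12 1,3-dimethoxy-2-methyl-1-(trimethylsilyloxy)buta-1,3-diene (ketene acetal geometry undefined), via lithium dienolate 11 (not isolated)
Conditions: LDA (commercial solution), THF, −78 °C; TMSCl, −78 °C to rt; filtration and concentration under argon
Reagents that add atoms: chlorotrimethylsilane, C[Si](C)(C)Cl
Why: Kinetic γ-deprotonation to a vinylogous ester enolate and O-silylation by the hard electrophile TMSCl (silyl ketene acetal formation); C2 bears no hydrogen, so only the C4 methyl can be deprotonated, and the moisture-sensitive diene is used directly.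

Step 8
Reactants: 7 benzyl 2-(benzyloxy)-4-(but-2-ynoyloxy)-3,6-dimethylbenzoate; 12 1,3-dimethoxy-2-methyl-1-(trimethylsilyloxy)buta-1,3-diene
Product: 15 benzyl 2-(benzyloxy)-4-[(2-hydroxy-4-methoxy-3,6-dimethylbenzoyl)oxy]-3,6-dimethylbenzoate, via cyclohexadiene cycloadduct 13 (not isolated), via aryl trimethylsilyl ether 14 (not isolated)
Conditions: 12 (3 equiv), PhMe, 110 °C, sealed tube; then 1 M HCl, THF, rt
Reagents that add atoms: none
Why: The electron-rich diene 12 and the electron-poor aryl ynoate 7 should combine in a normal-demand, strongly asynchronous Diels–Alder reaction (at the stepwise limit a vinylogous Mukaiyama–Michael addition followed by ring closure); the closest known reaction type is the cycloaddition of Brassard-type dienes with acetylenic esters followed by aromatizing elimination. Ring A is closed intermolecularly as a six-membered carbocycle by two new bonds, C5–C6 (diene CH2 terminus to the methyl-bearing ynoate β-carbon) and C1–C2 (ketene acetal carbon to the ynoate α-carbon), giving the cyclohexa-1,4-diene 13. Adduct 13 should lose methanol from its mixed O-methyl O-silyl ketal carbon together with a hydrogen of the ring CH2 to give aryl silyl ether 14, which the dilute acid work-up cleaves to the chelated phenol 15. The only stereocentre formed, the ketal carbon of 13, is racemic and is destroyed on aromatization, so no stereocontrol is required. The step needs regioselectivity, so that the oxygens end at C2 and C4 and the methyls at C3 and C6; this is secured by pairing the largest HOMO coefficient (the unsubstituted CH2 terminus of 12) with the largest LUMO coefficient (the β-carbon of 7). The aryl ester makes 7 a better acceptor than an alkyl butynoate, and 7 offers no other electron-poor π bond.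

Step 9
Reactants: 15 benzyl 2-(benzyloxy)-4-[(2-hydroxy-4-methoxy-3,6-dimethylbenzoyl)oxy]-3,6-dimethylbenzoate
Product: 16 benzyl 2-(benzyloxy)-4-[(2,4-dimethoxy-3,6-dimethylbenzoyl)oxy]-3,6-dimethylbenzoate
Conditions: MeI (excess), K2CO3, acetone, reflux
Reagents that add atoms: iodomethane, CI
Why: Williamson O-methylation; the chelated 2-OH of ring A is the only acidic hydroxyl because ring B is fully benzylated, and carbonate in acetone should leave the di-ortho-substituted aryl ester intact.

Step 10
Reactants: 16 benzyl 2-(benzyloxy)-4-[(2,4-dimethoxy-3,6-dimethylbenzoyl)oxy]-3,6-dimethylbenzoate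
Product: 17 diffractaic acid, 4-[(2,4-dimethoxy-3,6-dimethylbenzoyl)oxy]-2-hydroxy-3,6-dimethylbenzoic acid
Conditions: H2 (1 atm), 10% Pd/C, EtOAc, rt
Reagents that add atoms: none
Why: Catalytic hydrogenolysis of a benzyl ether and a benzyl ester in one operation; the aryl benzoate, the methyl ethers and the arenes are inert under these conditions, and a non-nucleophilic solvent excludes transesterification of the depside.

Compound list
1 | methyl 2,4-dihydroxy-3,6-dimethylbenzoate | COC(=O)c1c(C)cc(O)c(C)c1O | starting material
2 | methyl 4-(allyloxy)-2-hydroxy-3,6-dimethylbenzoate | C=CCOc1cc(C)c(C(=O)OC)c(O)c1C | intermediate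
3 | 4-(allyloxy)-2-hydroxy-3,6-dimethylbenzoic acid | C=CCOc1cc(C)c(C(=O)O)c(O)c1C | intermediate
4 | benzyl 4-(allyloxy)-2-(benzyloxy)-3,6-dimethylbenzoate | C=CCOc1cc(C)c(C(=O)OCc2ccccc2)c(OCc2ccccc2)c1C | intermediate
5 | benzyl 2-(benzyloxy)-4-hydroxy-3,6-dimethylbenzoate | Oc1cc(C)c(C(=O)OCc2ccccc2)c(OCc2ccccc2)c1C | intermediate
6 | but-2-ynoic acid | CC#CC(=O)O | starting material
7 | benzyl 2-(benzyloxy)-4-(but-2-ynoyloxy)-3,6-dimethylbenzoate | CC#CC(=O)Oc1cc(C)c(C(=O)OCc2ccccc2)c(OCc2ccccc2)c1C | intermediate
8 | methyl 2-methyl-3-oxobutanoate (methyl 2-methylacetoacetate, racemic) | COC(=O)C(C)C(C)=O | starting material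
9 | methyl 3,3-dimethoxy-2-methylbutanoate (racemic) | COC(=O)C(C)C(C)(OC)OC | intermediate (not isolated)
10 | methyl (E)-3-methoxy-2-methylbut-2-enoate | CO/C(C)=C(\C)C(=O)OC | intermediate
11 | lithium 1,3-dimethoxy-2-methylbuta-1,3-dien-1-olate | [Li+].C=C(OC)C(C)=C([O-])OC | intermediate (not isolated)
12 | 1,3-dimethoxy-2-methyl-1-(trimethylsilyloxy)buta-1,3-diene (C1=C2 geometry undefined, both isomers give the same arene) | C=C(OC)C(C)=C(OC)O[Si](C)(C)C | intermediate
13 | benzyl 2-(benzyloxy)-4-{[4,6-dimethoxy-2,5-dimethyl-6-(trimethylsilyloxy)cyclohexa-1,4-diene-1-carbonyl]oxy}-3,6-dimethylbenzoate (racemic) | COC1=C(C)C(OC)(O[Si](C)(C)C)C(C(=O)Oc2cc(C)c(C(=O)OCc3ccccc3)c(OCc3ccccc3)c2C)=C(C)C1 | intermediate (not isolated)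
14 | benzyl 2-(benzyloxy)-4-{[4-methoxy-3,6-dimethyl-2-(trimethylsilyloxy)benzoyl]oxy}-3,6-dimethylbenzoate | COc1cc(C)c(C(=O)Oc2cc(C)c(C(=O)OCc3ccccc3)c(OCc3ccccc3)c2C)c(O[Si](C)(C)C)c1C | intermediate (not isolated)
15 | benzyl 2-(benzyloxy)-4-[(2-hydroxy-4-methoxy-3,6-dimethylbenzoyl)oxy]-3,6-dimethylbenzoate | COc1cc(C)c(C(=O)Oc2cc(C)c(C(=O)OCc3ccccc3)c(OCc3ccccc3)c2C)c(O)c1C | intermediate
16 | benzyl 2-(benzyloxy)-4-[(2,4-dimethoxy-3,6-dimethylbenzoyl)oxy]-3,6-dimethylbenzoate | COc1cc(C)c(C(=O)Oc2cc(C)c(C(=O)OCc3ccccc3)c(OCc3ccccc3)c2C)c(OC)c1C | intermediate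
17 | diffractaic acid | COc1cc(C)c(C(=O)Oc2cc(C)c(C(=O)O)c(O)c2C)c(OC)c1C | target

Total step count: 10. Longest linear sequence: 8 steps (steps 1, 2, 3, 4, 5, 8, 9, 10); the diene branch (steps 6 and 7) joins at step 8.

Steps most likely to fail

Step 8. The cycloaddition at the β-methyl-substituted ynoate may be slow enough that thermal decomposition or adventitious hydrolysis of the diene outruns it, or addition may occur with the opposite orientation. The fallback gives up the annulation and forms the depside ester bond by mixed-anhydride acylation, all of it known chemistry. It sets out from 1, which is exhaustively methylated (MeI, K2CO3, DMF, 60 °C) to methyl 2,4-dimethoxy-3,6-dimethylbenzoate F1. Saponification (KOH, aq. DMSO, 100 °C) gives 2,4-dimethoxy-3,6-dimethylbenzoic acid F2. Trifluoroacetic anhydride in toluene at rt converts it to 2,4-dimethoxy-3,6-dimethylbenzoic trifluoroacetic anhydride F3, which acylates phenol 5 in the same flask. This comes back to the route at 16, so that steps 5 to 9 are not needed.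

Step 2. Hydrolysis may stall because the ester is flanked on both sides and deactivated by the neighbouring phenoxide; harsher conditions invite allyl-to-propenyl migration, and acidification may cause decarboxylation. The fallback changes the order of events and the mode of ester cleavage. It sets out from 2, whose 2-OH is benzylated first (BnBr, K2CO3, DMF, 60 °C) to methyl 4-(allyloxy)-2-(benzyloxy)-3,6-dimethylbenzoate F4. The methyl ester is then cleaved under anhydrous conditions with potassium trimethylsilanolate (THF, reflux) to 4-(allyloxy)-2-(benzyloxy)-3,6-dimethylbenzoic acid F5, which has no free ortho-hydroxyl to promote decarboxylation. Benzylation of the carboxylate (BnBr, K2CO3, DMF) comes back to the route at 4.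

Step 9. Alkylation of the chelated, doubly flanked phenol may be sluggish, and prolonged exposure to base may cleave the depside ester. The fallback replaces phenoxide alkylation by a Mitsunobu redox condensation under neutral conditions (MeOH, PPh3, DIAD, THF, 0 °C to rt), in which the phenol serves as the acid component and no free base is present. It sets out from 15 and comes back to the route at 16. Compounds beyond the list: none F0.

Further compounds
F1 | step 8 | methyl 2,4-dimethoxy-3,6-dimethylbenzoate | COC(=O)c1c(C)cc(OC)c(C)c1OC
F2 | step 8 | 2,4-dimethoxy-3,6-dimethylbenzoic acid | COc1cc(C)c(C(=O)O)c(OC)c1C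
F3 | step 8 | 2,4-dimethoxy-3,6-dimethylbenzoic trifluoroacetic anhydride | COc1cc(C)c(C(=O)OC(=O)C(F)(F)F)c(OC)c1C
F4 | step 2 | methyl 4-(allyloxy)-2-(benzyloxy)-3,6-dimethylbenzoate | C=CCOc1cc(C)c(C(=O)OC)c(OCc2ccccc2)c1C
F5 | step 2 | 4-(allyloxy)-2-(benzyloxy)-3,6-dimethylbenzoic acid | C=CCOc1cc(C)c(C(=O)O)c(OCc2ccccc2)c1C
F0 | step 9 | none | none
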